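## Structural features

Megaphone acetate joins a cyclohex-2-enone (ring A: C1 carbonyl, C2=C3, C4 bearing OMe, C5H2, C6 quaternary) to a 3,4,5-trimethoxyphenyl group (ring B). The link is the two-carbon bridge C8 (CH–CH3, bonded to C6) and C7 (CH–OAc, bonded to ring B), and these labels are kept for every intermediate. C6 also carries the allyl group, so C6 (R), C8 (S) and C7 (R) form an unbroken stereotriad whose central bond C6–C8 links a quaternary to a tertiary carbon. C4 (R) is 1,3 to C6, with OMe trans to allyl and cis to the C8 branch; this face is called alpha and the allyl face beta. The oxygens on C1 and C7 are 1,4-related, a dissonant pattern that no aldol or Michael pairing delivers.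

Three groups are fragile:
- the benzylic acetate on the electron-rich ring B (ionisation, elimination);
- the gamma-methoxy enone (dienolisation can shift the double bond or epimerise C4);
- the terminal alkene, which rules out late hydroboration, ozonolysis and hydrogenation.

The real difficulty is the crowded C6–C8 bond together with the relative and absolute configuration of the triad, not ring A itself. The key step exploits one feature: the contiguous carbons C6, C8 and C7 carry an acceptor (C1=O, on C6) at one end and a donor (ring B, on C7) at the other. Joining C6 to C7 in the retrosynthetic sense therefore gives a donor–acceptor cyclopropane, whose polarised C6–C7 bond is a latent C7 cation and a latent C6 enolate.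

## Logic of the disconnections

**11 to 9.** No skeletal bond is cut; the C2=C3 double bond is removed. The gamma-methoxy enone is the most sensitive part of ring A and would compete with every carbenoid, hydride and Lewis acid used earlier, so it is made last. Because C6 is quaternary, C2 is the only enolisable position of 9, so the forward dehydrogenation has no regiochemical choice. It must spare the allyl group and the benzylic acetate.

**9 to 7 (key disconnection).** The C6–CH2 bond to allyl and the C7–O bond to acetate are cut, and C6 is joined to C7. In one sentence: the three-membered ring of 7 is cleaved at C6–C7 by acetate, and the enol silane 8 that is set free is allylated at C6. The quaternary carbon, two of the three contiguous stereocentres, the acetate and the allyl group all disappear, and the dissonant 1,4 pattern is stored as ring strain in a rigid ring. The forward step needs inversion at C7, cleavage of C6–C7 rather than C6–C8, a regiodefined C1=C6 enolate, and allyl delivery to the beta face.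

**7 to 6.** The C4–H bond is cut and a second methoxy group is placed on C4. This removes the remote stereocentre and makes ring A symmetric apart from the spiro ring. The forward hydride delivery must come from the beta face. This is the one stage at which the alpha face is screened by a C6 substituent (C8), and the ketal must ionise without disturbing the three-membered ring.

**6 to 4 (through 5).** C1 is first taken back to the carbinol level. The C6–C8 and C7–C8 bonds are then cut, which lifts the CH–CH3 unit out of the ring. The crowded C6–C8 bond is thus made in a concerted, hydroxyl-directed [2+1] addition to a flat alkene instead of by substitution at a hindered centre. The forward step must add to the face syn to the C1 oxygen and must place the methyl group trans to ring B.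

**4 to 3.** The C1–H bond is cut. C1 is the only stereocentre set by an external chiral reagent. Its information is passed to C6, C7 and C8 and is then erased by oxidation. The forward reduction must be 1,2-selective and must distinguish the alkylidene-bearing alpha carbon from C2H2.

**3 to 1 and 2.** The C6=C7 double bond is cut in the aldol sense. A consonant 1,3 pair is easy to make, and the later insertion of C8 turns it into the dissonant 1,4 pair. Both fragments are achiral and purchasable. The forward step must stop at mono-condensation and give the E alkene.

## Other disconnections considered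

**Alternative 1:** The first cut that comes to mind is the C6–CH2 bond of the allyl group, made last.
- Forward step: the C6 enolate of the des-allyl enone A1 (or its allyl enol carbonate in a decarboxylative Tsuji–Trost reaction) would be allylated trans to the C4 methoxy group.
- The facial argument is the same as in the chosen plan. However, A1 still contains the crowded C6–C8 bond, the C7/C8 pair and the dissonant C1/C7 pattern, so the cut removes three carbons and none of the real difficulty.
- A1 has an acidic C6–H in a 4-methoxycyclohexenone. Strong base can shift the dienolate and expel methoxide, which ends in aromatisation, and it also attacks the benzylic ester, so a protecting-group exchange at C7 would be needed.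
- In the chosen plan the same type of enolate arises regiospecifically, under neutral conditions, in a ring that cannot aromatise.

**Alternative 2:** Cut C6–C8 directly as a union of two enolate carbons.
- Forward step: the silicon-tethered bis-enol ether A2 of the 2-allyl ring ketone and the aryl ethyl ketone would be oxidised with (NH4)2Ce(NO3)6 to the 1,4-diketone A3. C7 would then be reduced and acetylated.
- This is the shortest answer to the dissonant pattern, but the stereochemical analysis is unfavourable. The accessible Z enol ether, held parallel to the ring enol ether by the tether, places the C8 methyl group over the allyl group, which corresponds to the C6/C8 relation opposite to the target.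
- Felkin–Anh hydride delivery to the C7 ketone of A3, with C6 as the large group, corresponds to the 7-epimer.
- Nothing in the step fixes absolute configuration, and ring B competes for the oxidant.

**Alternative 3:** Cut C6–allyl in an aromatic precursor (alkylative dearomatisation).
- Forward step: the phenolate of A4 would be C-allylated at C6 to the 2,4-dienone A5, and the C4=C5 enol ether would then be saturated.
- Ring A would start flat and cheap, and A(1,3) control by C8 points to the correct face.
- The phenolate, however, offers O, C2 and C6. Attack at the unsubstituted C2 is less hindered and becomes irreversible through tautomerisation, and the O-allyl ether funnels to the same C2 product by Claisen rearrangement.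
- From A5, saturating only C4=C5 beside an allyl group and an enone, with hydrogen delivered to the beta face of C4, has no dependable solution.

Key step: step 6

Assumption: 1,1-diiodoethane, trimethylsilyl acetate, diallyl carbonate, the (S)-oxazaborolidine and (S)-t-BuPHOX are taken as purchased reagents; only 1 and 2 count as starting materials.

## Steps

Step 1
Reactants: 1 4,4-dimethoxycyclohexan-1-one; 2 3,4,5-trimethoxybenzaldehyde
Product: 3 (2E)-4,4-dimethoxy-2-[(3,4,5-trimethoxyphenyl)methylidene]cyclohexan-1-one
Conditions: NaOH (0.3 equiv), EtOH–H2O, 25 °C, 1 in twofold excess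
Reagents that add atoms: none
Why: Claisen–Schmidt condensation; 2 cannot enolise, the two alpha carbons of 1 are equivalent, and E1cB dehydration should give the more stable E alkene with ring B away from the carbonyl group. The excess of 1 holds back a second condensation and the ketal is inert to base.

Step 2
Reactants: 3 (2E)-4,4-dimethoxy-2-[(3,4,5-trimethoxyphenyl)methylidene]cyclohexan-1-one
Product: 4 (1R,2E)-4,4-dimethoxy-2-[(3,4,5-trimethoxyphenyl)methylidene]cyclohexan-1-ol
Conditions: (S)-Me-CBS oxazaborolidine (10 mol %), BH3·SMe2, THF, −20 °C
Reagents that add atoms: none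
Why: Corey–Bakshi–Shibata reduction; the alkylidene-bearing C6 acts as the large and C2H2 as the small flank of the carbonyl group, so the (S)-catalyst should deliver hydride to the face that gives the 1R carbinol (OH on the alpha face). The catalysed 1,2-reduction should outrun hydroboration of the styrene unit.

Step 3
Reactants: 4 (1R,2E)-4,4-dimethoxy-2-[(3,4,5-trimethoxyphenyl)methylidene]cyclohexan-1-ol
Product: 5 (1R,2S,3R,4R)-7,7-dimethoxy-1-methyl-2-(3,4,5-trimethoxyphenyl)spiro[2.5]octan-4-ol
Conditions: Et2Zn, CH3CHI2, CH2Cl2, −15 to 0 °C
Reagents that add atoms: 1,1-diiodoethane CC(I)I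
Why: Hydroxyl-directed Simmons–Smith cyclopropanation (Furukawa variant) with an ethylidene carbenoid; the zinc alkoxide should deliver C8 to the alkene face syn to the C1 oxygen (alpha), and the stereospecific syn addition keeps ring B cis to C5, which fixes C6 and C7. With zinc held on the C1 side, the carbenoid methyl group should lie over the vinylic hydrogen of C7 and away from ring B, which fixes C8 with methyl trans to aryl.

Step 4
Reactants: 5 (1R,2S,3R,4R)-7,7-dimethoxy-1-methyl-2-(3,4,5-trimethoxyphenyl)spiro[2.5]octan-4-ol
Product: 6 (1R,2S,3R)-7,7-dimethoxy-1-methyl-2-(3,4,5-trimethoxyphenyl)spiro[2.5]octan-4-one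
Conditions: Pr4N[RuO4] (5 mol %), N-methylmorpholine N-oxide, 4 Å MS, CH2Cl2, 25 °C
Reagents that add atoms: none
Why: Ley–Griffith oxidation; the neutral medium should avoid ionisation of the acid-labile cyclopropylcarbinol and loss of the ketal. The C1 stereocentre has passed on its information and is erased, and the donor–acceptor pair across C6–C7 is switched on.

Step 5
Reactants: 6 (1R,2S,3R)-7,7-dimethoxy-1-methyl-2-(3,4,5-trimethoxyphenyl)spiro[2.5]octan-4-one
Product: 7 (1R,2S,3R,7S)-7-methoxy-1-methyl-2-(3,4,5-trimethoxyphenyl)spiro[2.5]octan-4-one
Conditions: Et3SiH, Me3SiOTf (10 mol %), CH2Cl2, −78 °C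
Reagents that add atoms: none
Why: Ionic silane reduction of a ketal to an ether through its oxocarbenium ion; at −78 °C the silyl triflate should ionise the ketal much faster than it activates the ketone or the three-membered ring. In the chair with the aryl-bearing C7 equatorial, C8 is the axial substituent on C6 and screens the alpha face of C4, so hydride should enter from the beta face and leave OMe alpha, cis to C8.

Step 6
Reactants: 7 (1R,2S,3R,7S)-7-methoxy-1-methyl-2-(3,4,5-trimethoxyphenyl)spiro[2.5]octan-4-one
Product: 9 (1R,2S)-2-[(1R,5S)-1-allyl-5-methoxy-2-oxocyclohexyl]-1-(3,4,5-trimethoxyphenyl)propyl acetate, via acetoxy enol silane 8 (not isolated)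
Conditions: Me3SiOAc, Me3SiOTf (15 mol %), CH2Cl2, −78 to −40 °C, then Et3N, evaporation; Pd2(dba)3 (2.5 mol %), (S)-t-BuPHOX (6 mol %), diallyl carbonate, Bu4N[Ph3SiF2] (35 mol %), THF, 25 °C
Reagents that add atoms: trimethylsilyl acetate CC(=O)O[Si](C)(C)C; diallyl carbonate C=CCOC(=O)OCC=C
Why: Proposed new method: Me3SiOTf silylates the C1 carbonyl oxygen of 7, the pull of the resulting oxocarbenium ion and the push of ring B polarise the C6–C7 bond, and the carbonyl oxygen of Me3SiOAc attacks C7 from the rear, which gives 8 and hands the silyl cation back to triflate, so the opening is catalytic and loses no atom. The closest known reaction types are the opening of cyclopropyl ketones by Me3SiI to gamma-iodo enol silanes and the Lewis acid promoted SN2-type opening of donor–acceptor cyclopropanes by oxygen nucleophiles; the second stage is the known fluoride-triggered Tsuji–Trost allylation of tetrasubstituted enol silanes with zerovalent palladium and an allyl carbonate, and only the use of acetate and the coupling of both events across one C–C bond are new. No ring is closed: the three-membered ring is opened in the reverse sense of a 3-exo-tet closure. C7 is set by inversion (the S centre of 7 becomes the R centre of 8), and a looser ion pair should give the same result, because in the cation with H8 eclipsing the aryl plane the bulky C6 residue blocks the other face. C8 is not touched and carries over the configuration fixed in step 3. C6 is set when the enolate freed from 8 meets the pi-allyl palladium cation: A(1,3) strain between the C1 oxygen and C8 turns H8 towards that oxygen, the CH(OAc)Ar group then covers the alpha face together with the C4 methoxy group, and the (S)-ligand favours the same beta attack, so three elements are matched. The step needs cleavage of C6–C7 and not C6–C8, which the cation-stabilising ring B on C7 secures, and a C1=C6 enolate free of its C1=C2 isomer, which follows from the way it is formed and from the absence of a proton source.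

Step 7
Reactants: 9 (1R,2S)-2-[(1R,5S)-1-allyl-5-methoxy-2-oxocyclohexyl]-1-(3,4,5-trimethoxyphenyl)propyl acetate
Product: 11 megaphone acetate (1R,2S)-2-[(1R,5R)-1-allyl-5-methoxy-2-oxocyclohex-3-en-1-yl]-1-(3,4,5-trimethoxyphenyl)propyl acetate, via enol silane 10 (not isolated)
Conditions: LiN(SiMe3)2, Me3SiCl, THF, −78 °C; then IBX, DMSO, 25 °C
Reagents that add atoms: none
Why: Kinetic enol silane formation (only C2 carries alpha hydrogens, and the ketone is more acidic than the acetate) followed by IBX dehydrogenation of the enol silane; no stereocentre is touched. A Saegusa–Ito oxidation with Pd(OAc)2 is avoided because the C2 palladium enolate could add to the allyl group.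

## Compound list

1 | 4,4-dimethoxycyclohexan-1-one | COC1(OC)CCC(=O)CC1 | starting material
2 | 3,4,5-trimethoxybenzaldehyde | COc1cc(C=O)cc(OC)c1OC | starting material
3 | (2E)-4,4-dimethoxy-2-[(3,4,5-trimethoxyphenyl)methylidene]cyclohexan-1-one | O=C1CCC(OC)(OC)C/C1=C\c1cc(OC)c(OC)c(OC)c1 | intermediate
4 | (1R,2E)-4,4-dimethoxy-2-[(3,4,5-trimethoxyphenyl)methylidene]cyclohexan-1-ol | O[C@@H]1CCC(OC)(OC)C/C1=C\c1cc(OC)c(OC)c(OC)c1 | intermediate
5 | (1R,2S,3R,4R)-7,7-dimethoxy-1-methyl-2-(3,4,5-trimethoxyphenyl)spiro[2.5]octan-4-ol | O[C@@H]1CCC(OC)(OC)C[C@]12[C@H](C)[C@H]2c1cc(OC)c(OC)c(OC)c1 | intermediate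
6 | (1R,2S,3R)-7,7-dimethoxy-1-methyl-2-(3,4,5-trimethoxyphenyl)spiro[2.5]octan-4-one | O=C1CCC(OC)(OC)C[C@]12[C@H](C)[C@H]2c1cc(OC)c(OC)c(OC)c1 | intermediate
7 | (1R,2S,3R,7S)-7-methoxy-1-methyl-2-(3,4,5-trimethoxyphenyl)spiro[2.5]octan-4-one | O=C1CC[C@H](OC)C[C@]12[C@H](C)[C@H]2c1cc(OC)c(OC)c(OC)c1 | intermediate
8 | (1R,2S)-2-[(5S)-5-methoxy-2-(trimethylsilyloxy)cyclohex-1-en-1-yl]-1-(3,4,5-trimethoxyphenyl)propyl acetate | C[Si](C)(C)OC1=C([C@H](C)[C@@H](OC(C)=O)c2cc(OC)c(OC)c(OC)c2)C[C@@H](OC)CC1 | intermediate
9 | (1R,2S)-2-[(1R,5S)-1-allyl-5-methoxy-2-oxocyclohexyl]-1-(3,4,5-trimethoxyphenyl)propyl acetate | C=CC[C@]1([C@H](C)[C@@H](OC(C)=O)c2cc(OC)c(OC)c(OC)c2)C[C@@H](OC)CCC1=O | intermediate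
10 | (1R,2S)-2-[(1R,5S)-1-allyl-5-methoxy-2-(trimethylsilyloxy)cyclohex-2-en-1-yl]-1-(3,4,5-trimethoxyphenyl)propyl acetate | C=CC[C@]1([C@H](C)[C@@H](OC(C)=O)c2cc(OC)c(OC)c(OC)c2)C[C@@H](OC)CC=C1O[Si](C)(C)C | intermediate
11 | megaphone acetate, (1R,2S)-2-[(1R,5R)-1-allyl-5-methoxy-2-oxocyclohex-3-en-1-yl]-1-(3,4,5-trimethoxyphenyl)propyl acetate | C=CC[C@]1([C@H](C)[C@@H](OC(C)=O)c2cc(OC)c(OC)c(OC)c2)C[C@@H](OC)C=CC1=O | target

Total step count: 7. Longest linear sequence: 7 steps (from 1 or 2 to 11).

## Least certain steps

**Step 6 (key step, new method).**
- What may go wrong in the first stage: full ionisation at C7 may outrun capture by acetate. It could be followed by loss of H8, closure through the enol oxygen, participation of the C4 methoxy oxygen, or erosion of the C7 configuration.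
- What may go wrong in the second stage: the free enolate may displace or be acylated by the neighbouring acetate before it is allylated.
- Fallback: it separates the events, uses known chemistry, sets out from 7 and returns at 8. Acetolysis with Sc(OTf)3 in acetic acid, a Lewis acid opening of a donor–acceptor cyclopropane by an oxygen nucleophile, gives (1R,2S)-2-[(5S)-5-methoxy-2-oxocyclohexyl]-1-(3,4,5-trimethoxyphenyl)propyl acetate F1 as a pair of C6 epimers. Thermodynamic enol silane formation (Me3SiCl, NaI, Et3N, MeCN) then gives 8, which is freed from its C1=C2 isomer and allylated as in the second stage of step 6.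

**Step 3.**
- What may go wrong: transfer of the substituted carbenoid to a trisubstituted alkene may be slow. Control over the orientation of the methyl group, which decides C8 and hence the whole triad, may be poor. The zinc salts may also strip the ketal.
- Fallback: it exchanges the roles in the [2+1] addition, sets out from 1 and 2 and returns at 6.
  - Formylation of 1 (HCO2Et, NaH) gives 2-(hydroxymethylidene)-4,4-dimethoxycyclohexan-1-one F2.
  - Deformylative diazo transfer (TsN3, Et3N) gives 2-diazo-4,4-dimethoxycyclohexan-1-one F3.
  - Julia–Kocienski olefination of 2 with 5-(ethylsulfonyl)-1-phenyl-1H-tetrazole and KN(SiMe3)2 gives 1,2,3-trimethoxy-5-[(1E)-prop-1-en-1-yl]benzene F4.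
  - Cyclopropanation of F4 by F3 with Rh2(PTTL)4, as the enantiomer required for the (1R,2S,3R) product, at −78 °C gives 6. The aryl/methyl trans relation is then fixed by stereospecific addition to the E alkene.

**Step 5.**
- What may go wrong: the silyl triflate may also activate the donor–acceptor ring, so that C7 is reduced. Ring B may capture the C4 cation across the ring. The facial bias of a cyclopropane carbon as axial group may be small.
- Fallback: it avoids any cation at C4, sets out from 6 and returns at 7. Mild hydrolysis (oxalic acid on silica gel, CH2Cl2) gives (1R,2S,3R)-1-methyl-2-(3,4,5-trimethoxyphenyl)spiro[2.5]octane-4,7-dione F5. LiBH(s-Bu)3 at −78 °C reduces the less hindered C4 carbonyl group by equatorial attack to (1R,2S,3R,7S)-7-hydroxy-1-methyl-2-(3,4,5-trimethoxyphenyl)spiro[2.5]octan-4-one F6. Me3OBF4 with 1,8-bis(dimethylamino)naphthalene then gives 7.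

**Step 7.**
- What may go wrong: further dehydrogenation towards the dienone, oxidation at the electron-rich ring B, or incomplete silylation of the hindered ketone.
- Fallback: it replaces the oxidation by a syn elimination, sets out from 10 and returns at 11. PhSeCl at −78 °C reacts with the enol silane in preference to the allyl group and gives the C2 phenylselanyl derivative of 9 F7. H2O2 with pyridine at 0 °C then forms the selenoxide, which eliminates to 11.

## Further compounds

F1 | step 6 | (1R,2S)-2-[(5S)-5-methoxy-2-oxocyclohexyl]-1-(3,4,5-trimethoxyphenyl)propyl acetate (C6 epimers) | O=C1CC[C@H](OC)CC1[C@H](C)[C@@H](OC(C)=O)c1cc(OC)c(OC)c(OC)c1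
F2 | step 3 | 2-(hydroxymethylidene)-4,4-dimethoxycyclohexan-1-one | O=C1CCC(OC)(OC)CC1=CO
F3 | step 3 | 2-diazo-4,4-dimethoxycyclohexan-1-one | O=C1CCC(OC)(OC)CC1=[N+]=[N-]
F4 | step 3 | 1,2,3-trimethoxy-5-[(1E)-prop-1-en-1-yl]benzene | C/C=C/c1cc(OC)c(OC)c(OC)c1
F5 | step 5 | (1R,2S,3R)-1-methyl-2-(3,4,5-trimethoxyphenyl)spiro[2.5]octane-4,7-dione | O=C1CCC(=O)C[C@]12[C@H](C)[C@H]2c1cc(OC)c(OC)c(OC)c1
F6 | step 5 | (1R,2S,3R,7S)-7-hydroxy-1-methyl-2-(3,4,5-trimethoxyphenyl)spiro[2.5]octan-4-one | O=C1CC[C@H](O)C[C@]12[C@H](C)[C@H]2c1cc(OC)c(OC)c(OC)c1
F7 | step 7 | C2 phenylselanyl derivative of 9 (C2 epimers) | C=CC[C@]1([C@H](C)[C@@H](OC(C)=O)c2cc(OC)c(OC)c(OC)c2)C[C@@H](OC)CC([Se]c2ccccc2)C1=O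
A1 | alternative 1 | des-allyl enone, (1R,2S)-2-[(5R)-5-methoxy-2-oxocyclohex-3-en-1-yl]-1-(3,4,5-trimethoxyphenyl)propyl acetate (C6 epimers) | O=C1C=C[C@H](OC)CC1[C@H](C)[C@@H](OC(C)=O)c1cc(OC)c(OC)c(OC)c1
A2 | alternative 2 | dimethylsilyl bis-enol ether of the 2-allyl-4-methoxy ring ketone and the aryl ethyl ketone (Z enol ether) | C=CCC1=C(O[Si](C)(C)O/C(=C\C)c2cc(OC)c(OC)c(OC)c2)CC[C@H](OC)C1
A3 | alternative 2 | 1,4-diketone, 2-allyl-4-methoxy-2-[1-oxo-1-(3,4,5-trimethoxyphenyl)propan-2-yl]cyclohexan-1-one | C=CC[C@]1([C@H](C)C(=O)c2cc(OC)c(OC)c(OC)c2)C[C@@H](OC)CCC1=O
A4 | alternative 3 | (1R,2S)-2-(2-hydroxy-5-methoxyphenyl)-1-(3,4,5-trimethoxyphenyl)propyl acetate | C[C@@H](c1cc(OC)ccc1O)[C@@H](OC(C)=O)c1cc(OC)c(OC)c(OC)c1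
A5 | alternative 3 | 6-allyl-4-methoxycyclohexa-2,4-dienone bearing the C8–C7 side chain on C6 | C=CC[C@]1([C@H](C)[C@@H](OC(C)=O)c2cc(OC)c(OC)c(OC)c2)C=C(OC)C=CC1=O
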